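**Plan**

1. The target is a homoallylic acetate: C2′ is joined through C1′ to C6 of the ring double bond C5=C6, and C5 sits next to the C4 carbinol. The retrosynthesis cuts C1′–C2′ as an allylboration, which places boron on C5 and an exocyclic C6=C1′ methylene in the ring fragment and leaves tetradecanal as the chain fragment.
2. This 2‑methylenecyclohexyl boronate is then cut at C4–C5 and C1–C6 as the Diels–Alder adduct of an allenylboronic ester and a (1Z,3E)‑1‑acetoxy‑2‑methoxy‑4‑silyloxybutadiene. The diene already carries O1 as acetate, the C2 enol ether and O4 as silyl ether.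
3. Forward: diene from but‑2‑yne‑1,4‑diol (4 steps), [4+2] to build the ring, allylboration to join the chain and turn the ring into the cyclohexa‑2,5‑diene, acetylation of O2′, desilylation of O4.
4. Stereochemistry: O1/O4 cis from suprafacial addition to the out,out‑dioxygenated diene; C5–B trans to both from exo boron; C2′ by chirality transfer from C5 through a chair; absolute configuration from a chiral phosphoric acid that lets only one enantiomer of the boronate react.
5. Boron is the only helper group and leaves in the key step; the three oxygens are differentiated from the start (enol acetate, silyl dienol ether, new alkoxide).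

Key step: step 6

Remark: 7 is racemic and its SMILES shows the enantiomer consumed in step 6. The (S)‑antipode of the acid is proposed by analogy with its Si‑face preference for aliphatic aldehydes; if the matched sense proves opposite, the (R)‑antipode is used. Ring atoms are numbered as in the name of the target (C1 = CHOAc, C2 = C–OMe, C4 = CHOH, C6 = chain‑bearing carbon).

Step 1
Reactants: 1 but‑2‑yne‑1,4‑diol
Product: 2 4‑hydroxybut‑2‑yn‑1‑yl acetate
Conditions: Ac2O (1.0 equiv), 1 (3 equiv), Et3N, 4‑(dimethylamino)pyridine (cat.), THF, 0 °C to rt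
Reagents that add atoms: acetic anhydride, CC(=O)OC(C)=O
Why: Statistical mono‑esterification of a symmetric diol, with the diol in excess so that the diacetate should stay minor; no stereocentre.

Step 2
Reactants: 2 4‑hydroxybut‑2‑yn‑1‑yl acetate
Product: 3 4‑oxobut‑2‑yn‑1‑yl acetate
Conditions: TEMPO (2,2,6,6‑tetramethylpiperidin‑1‑oxyl, 10 mol %), PhI(OAc)2 (1.1 equiv), CH2Cl2, rt
Reagents that add atoms: none
Why: Oxoammonium (TEMPO) oxidation of a primary propargylic alcohol to the ynal under near‑neutral conditions that leave the acetate untouched.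

Step 3
Reactants: 3 4‑oxobut‑2‑yn‑1‑yl acetate
Product: 4 (2E)‑2‑methoxy‑4‑oxobut‑2‑en‑1‑yl acetate
Conditions: MeOH (3 equiv), DABCO (1,4‑diazabicyclo[2.2.2]octane, 10 mol %), CH2Cl2, 0 °C
Reagents that add atoms: methanol, CO
Why: Amine‑catalysed oxa‑Michael addition of methanol to the ynal places the methoxy group on the carbon that becomes ring C2; the double‑bond geometry of 4 is erased in step 4.

Step 4
Reactants: 4 (2E)‑2‑methoxy‑4‑oxobut‑2‑en‑1‑yl acetate
Product: 5 (1Z,3E)‑4‑[(tert‑butyldimethylsilyl)oxy]‑2‑methoxybuta‑1,3‑dien‑1‑yl acetate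
Conditions: TBSOTf (1.2 equiv), Et3N (2.0 equiv), Et2O, −78 to 0 °C
Reagents that add atoms: tert‑butyldimethylsilyl trifluoromethanesulfonate, CC(C)(C)[Si](C)(C)OS(=O)(=O)C(F)(F)F
Why: Silyl dienol ether formation from an enal: O‑silylation of the vinylogous formate gives a 1‑silyloxy‑3‑methoxyallyl cation that loses a γ‑proton from the acetoxymethyl group, the s‑trans enal giving the 3E silyloxyvinyl end and the acetoxy group taking the position anti to the chain (1Z), as expected for acyloxy‑substituted oxygenated dienes.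

Step 5
Reactants: 5 (1Z,3E)‑4‑[(tert‑butyldimethylsilyl)oxy]‑2‑methoxybuta‑1,3‑dien‑1‑yl acetate; 6 4,4,5,5‑tetramethyl‑2‑(propa‑1,2‑dien‑1‑yl)‑1,3,2‑dioxaborolane (allenylboronic acid pinacol ester)
Product: 7 rac‑(1S,4R,5S)‑4‑[(tert‑butyldimethylsilyl)oxy]‑2‑methoxy‑6‑methylidene‑5‑(4,4,5,5‑tetramethyl‑1,3,2‑dioxaborolan‑2‑yl)cyclohex‑2‑en‑1‑yl acetate
Conditions: 6 (1.5 equiv), BHT (cat.), toluene, 90 °C, sealed tube; filtration through Et3N‑deactivated silica
Reagents that add atoms: none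
Why: Thermal Diels–Alder reaction at the boron‑bearing C=C of the allene, in which the acetoxy‑bearing diene terminus (made the most nucleophilic by the 2‑methoxy and 4‑silyloxy donors) bonds to the central allene carbon β to boron, suprafacial addition to the out,out‑dioxygenated diene sets O1 and O4 cis, and the bulky dioxaborolane should take the exo position so that boron ends trans to both oxygens.

Step 6
Reactants: 7 rac‑(1S,4R,5S)‑4‑[(tert‑butyldimethylsilyl)oxy]‑2‑methoxy‑6‑methylidene‑5‑(4,4,5,5‑tetramethyl‑1,3,2‑dioxaborolan‑2‑yl)cyclohex‑2‑en‑1‑yl acetate; 8 tetradecanal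
Product: 10 (1S,4R)‑4‑[(tert‑butyldimethylsilyl)oxy]‑6‑[(2R)‑2‑hydroxypentadecyl]‑2‑methoxycyclohexa‑2,5‑dien‑1‑yl acetate, via O‑pinacolboryl borate ester 9 (not isolated)
Conditions: (S)‑3,3′‑bis(2,4,6‑triisopropylphenyl)‑1,1′‑binaphthyl‑2,2′‑diyl hydrogen phosphate (10 mol %), rac‑7 (2.2 equiv), 8 (1.0 equiv), 4 Å MS, toluene, −20 °C; then aq. NaHCO3
Reagents that add atoms: none
Why: Boron of 7 binds the aldehyde oxygen and the exocyclic methylene carbon C1′ attacks the carbonyl carbon through a closed six‑membered chair (type 1 allylboration, SE2′), so the C1′–C2′ bond forms while the C6=C1′ double bond moves into the ring as C5=C6 and completes the cyclohexa‑2,5‑diene. The closest known reaction types are the chirality‑transferring addition of α‑substituted allylboronic esters to aldehydes and the chiral‑phosphoric‑acid‑catalysed kinetic resolution of racemic secondary allylboronic esters. No ring is closed. The new C2′ stereocentre is controlled by the C5–B stereocentre: the ring forces C4 into the pseudo‑equatorial position of the chair (it must end cis to C1 across the new ring double bond) and the tridecyl chain sits equatorial, so boron anti to the C1 and C4 oxygens delivers C1′ to the Si face and gives (2′R) beside the (1S,4R) ring. The acid, hydrogen‑bonded to a dioxaborolane oxygen, should accelerate only the enantiomer of 7 whose chair presents that Si face, which fixes the absolute configuration of all three stereocentres of the target. The step needs γ‑selectivity (secured by the boronic ester, which undergoes no 1,3‑boron shift), enantiomer discrimination (matched against mismatched chair) and survival of the enol ether and the allylic oxygens (low temperature, sieves, a hindered acid in catalytic amount, basic work‑up).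

Step 7
Reactants: 10 (1S,4R)‑4‑[(tert‑butyldimethylsilyl)oxy]‑6‑[(2R)‑2‑hydroxypentadecyl]‑2‑methoxycyclohexa‑2,5‑dien‑1‑yl acetate
Product: 11 (1S,4R)‑6‑[(2R)‑2‑(acetyloxy)pentadecyl]‑4‑[(tert‑butyldimethylsilyl)oxy]‑2‑methoxycyclohexa‑2,5‑dien‑1‑yl acetate
Conditions: Ac2O, pyridine, 4‑(dimethylamino)pyridine (cat.), CH2Cl2, 0 °C to rt
Reagents that add atoms: acetic anhydride, CC(=O)OC(C)=O
Why: Nucleophile‑catalysed acylation of the only free hydroxyl under basic conditions that spare the enol ether and the silyl ether; no stereocentre is touched.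

Step 8
Reactants: 11 (1S,4R)‑6‑[(2R)‑2‑(acetyloxy)pentadecyl]‑4‑[(tert‑butyldimethylsilyl)oxy]‑2‑methoxycyclohexa‑2,5‑dien‑1‑yl acetate
Product: 12 (1S,4R)‑6‑[(2R)‑2‑(acetyloxy)pentadecyl]‑4‑hydroxy‑2‑methoxycyclohexa‑2,5‑dien‑1‑yl acetate
Conditions: Bu4NF (1.5 equiv), AcOH (1.5 equiv), THF, 0 °C
Reagents that add atoms: none
Why: Fluoride cleaves the silyl ether at O4 while acetic acid buffers the alkoxide, so that neither acetate should be cleaved or transferred and no strong acid reaches the enol ether; no stereocentre is touched.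

**Compound list**

1 | but‑2‑yne‑1,4‑diol | OCC#CCO | starting material
2 | 4‑hydroxybut‑2‑yn‑1‑yl acetate | CC(=O)OCC#CCO | intermediate
3 | 4‑oxobut‑2‑yn‑1‑yl acetate | CC(=O)OCC#CC=O | intermediate
4 | (2E)‑2‑methoxy‑4‑oxobut‑2‑en‑1‑yl acetate | CC(=O)OC/C(OC)=C\C=O | intermediate
5 | (1Z,3E)‑4‑[(tert‑butyldimethylsilyl)oxy]‑2‑methoxybuta‑1,3‑dien‑1‑yl acetate | CC(=O)O/C=C(OC)/C=C/O[Si](C)(C)C(C)(C)C | intermediate
6 | 4,4,5,5‑tetramethyl‑2‑(propa‑1,2‑dien‑1‑yl)‑1,3,2‑dioxaborolane | C=C=CB1OC(C)(C)C(C)(C)O1 | starting material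
7 | rac‑(1S,4R,5S)‑4‑[(tert‑butyldimethylsilyl)oxy]‑2‑methoxy‑6‑methylidene‑5‑(4,4,5,5‑tetramethyl‑1,3,2‑dioxaborolan‑2‑yl)cyclohex‑2‑en‑1‑yl acetate | C=C1[C@H](B2OC(C)(C)C(C)(C)O2)[C@@H](O[Si](C)(C)C(C)(C)C)C=C(OC)[C@H]1OC(C)=O | intermediate
8 | tetradecanal | CCCCCCCCCCCCCC=O | starting material
9 | (1S,4R)‑4‑[(tert‑butyldimethylsilyl)oxy]‑2‑methoxy‑6‑{(2R)‑2‑[(4,4,5,5‑tetramethyl‑1,3,2‑dioxaborolan‑2‑yl)oxy]pentadecyl}cyclohexa‑2,5‑dien‑1‑yl acetate | CCCCCCCCCCCCC[C@H](CC1=C[C@@H](O[Si](C)(C)C(C)(C)C)C=C(OC)[C@H]1OC(C)=O)OB1OC(C)(C)C(C)(C)O1 | intermediate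
10 | (1S,4R)‑4‑[(tert‑butyldimethylsilyl)oxy]‑6‑[(2R)‑2‑hydroxypentadecyl]‑2‑methoxycyclohexa‑2,5‑dien‑1‑yl acetate | CCCCCCCCCCCCC[C@@H](O)CC1=C[C@@H](O[Si](C)(C)C(C)(C)C)C=C(OC)[C@H]1OC(C)=O | intermediate
11 | (1S,4R)‑6‑[(2R)‑2‑(acetyloxy)pentadecyl]‑4‑[(tert‑butyldimethylsilyl)oxy]‑2‑methoxycyclohexa‑2,5‑dien‑1‑yl acetate | CCCCCCCCCCCCC[C@H](CC1=C[C@@H](O[Si](C)(C)C(C)(C)C)C=C(OC)[C@H]1OC(C)=O)OC(C)=O | intermediate
12 | (1S,4R)‑6‑[(2R)‑2‑(acetyloxy)pentadecyl]‑4‑hydroxy‑2‑methoxycyclohexa‑2,5‑dien‑1‑yl acetate | CCCCCCCCCCCCC[C@H](CC1=C[C@@H](O)C=C(OC)[C@H]1OC(C)=O)OC(C)=O | target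

**Step count and risks**

Total steps: 8. Longest linear sequence: 8 steps (1 to 12); 6 and 8 are bought.

Steps most likely to fail:

Step 5. The boronate is only a weakly activated dienophile, so the cycloaddition may be slower than thermal decomposition or geometric isomerisation of the diene; boron may also partly take the endo position, or the adduct may lose boron and the neighbouring silyloxy group by β‑elimination. Fallback, from 5 back to 7: cobalt‑catalysed neutral [4+2] cycloaddition of 5 with commercial methyl prop‑2‑yn‑1‑yl carbonate (CoBr2, N‑mesityl‑1‑(pyridin‑2‑yl)methanimine, Zn, ZnI2, CH2Cl2, rt), a ligand type that places the alkyne substituent 1,3 to the 2‑donor of the diene, should give the cis‑dioxygenated dienylmethyl carbonate rac‑[(3R,6S)‑6‑(acetyloxy)‑3‑[(tert‑butyldimethylsilyl)oxy]‑5‑methoxycyclohexa‑1,4‑dien‑1‑yl]methyl methyl carbonate F1 without any activating group on the alkyne. Copper‑catalysed γ‑selective boryl substitution of this primary allylic carbonate (CuOtBu, Xantphos, B2pin2, THF, 0 °C) should then add boron to C5 from the face opposite the two ring oxygens, expel the carbonate and return to 7.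

Step 6. The acid may discriminate poorly between the two enantiomers of 7, or it may ionise the C4 silyloxy group or hydrolyse the enol ether before the slow, hindered allyl transfer occurs. Fallback, from 5 back to 10, without acid or catalyst: Diels–Alder reaction of 5 with the chiral allenylboronic ester (4R,5R)‑4,5‑dicyclohexyl‑2‑(propa‑1,2‑dien‑1‑yl)‑1,3,2‑dioxaborolane F2 (from allenylmagnesium bromide, B(OMe)3 and (R,R)‑1,2‑dicyclohexylethane‑1,2‑diol) gives two diastereomeric exo adducts. The adduct with the wanted ring, (1S,4R,5S)‑4‑[(tert‑butyldimethylsilyl)oxy]‑5‑[(4R,5R)‑4,5‑dicyclohexyl‑1,3,2‑dioxaborolan‑2‑yl]‑2‑methoxy‑6‑methylidenecyclohex‑2‑en‑1‑yl acetate F3, is separated by chromatography from its (1R,4S,5R) ring diastereomer F4. F3 is warmed with 8 (toluene, 50 °C), the same chair transfers chirality to give the dicyclohexyl‑dioxaborolanyl borate ester of 10 F5, and NaHCO3 work‑up returns to 10.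

Step 8. The liberated O4 alkoxide may take the acetyl group from O1 across the boat‑shaped ring, or ionisation at C4 may lead to elimination and aromatisation. Fallback, from 4 back to 12, with a silyl group that comes off under much milder conditions: 4 with Et3SiOTf/Et3N gives (1Z,3E)‑2‑methoxy‑4‑[(triethylsilyl)oxy]buta‑1,3‑dien‑1‑yl acetate F6. Cycloaddition with 6 as in step 5 gives rac‑(1S,4R,5S)‑2‑methoxy‑6‑methylidene‑5‑(4,4,5,5‑tetramethyl‑1,3,2‑dioxaborolan‑2‑yl)‑4‑[(triethylsilyl)oxy]cyclohex‑2‑en‑1‑yl acetate F7. Allylboration of 8 as in step 6 gives, through the pinacolboryl borate ester F8, (1S,4R)‑6‑[(2R)‑2‑hydroxypentadecyl]‑2‑methoxy‑4‑[(triethylsilyl)oxy]cyclohexa‑2,5‑dien‑1‑yl acetate F9. Acetylation gives (1S,4R)‑6‑[(2R)‑2‑(acetyloxy)pentadecyl]‑2‑methoxy‑4‑[(triethylsilyl)oxy]cyclohexa‑2,5‑dien‑1‑yl acetate F10, and HF·pyridine buffered with excess pyridine (THF, 0 °C) then returns to 12.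

**Further compounds**

F1 | step 5 | rac‑[(3R,6S)‑6‑(acetyloxy)‑3‑[(tert‑butyldimethylsilyl)oxy]‑5‑methoxycyclohexa‑1,4‑dien‑1‑yl]methyl methyl carbonate | COC(=O)OCC1=C[C@@H](O[Si](C)(C)C(C)(C)C)C=C(OC)[C@H]1OC(C)=O
F2 | step 6 | (4R,5R)‑4,5‑dicyclohexyl‑2‑(propa‑1,2‑dien‑1‑yl)‑1,3,2‑dioxaborolane | C=C=CB1O[C@H](C2CCCCC2)[C@@H](C2CCCCC2)O1
F3 | step 6 | (1S,4R,5S)‑4‑[(tert‑butyldimethylsilyl)oxy]‑5‑[(4R,5R)‑4,5‑dicyclohexyl‑1,3,2‑dioxaborolan‑2‑yl]‑2‑methoxy‑6‑methylidenecyclohex‑2‑en‑1‑yl acetate | C=C1[C@H](B2O[C@H](C3CCCCC3)[C@@H](C3CCCCC3)O2)[C@@H](O[Si](C)(C)C(C)(C)C)C=C(OC)[C@H]1OC(C)=O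
F4 | step 6 | (1R,4S,5R)‑4‑[(tert‑butyldimethylsilyl)oxy]‑5‑[(4R,5R)‑4,5‑dicyclohexyl‑1,3,2‑dioxaborolan‑2‑yl]‑2‑methoxy‑6‑methylidenecyclohex‑2‑en‑1‑yl acetate | C=C1[C@@H](B2O[C@H](C3CCCCC3)[C@@H](C3CCCCC3)O2)[C@H](O[Si](C)(C)C(C)(C)C)C=C(OC)[C@@H]1OC(C)=O
F5 | step 6 | (1S,4R)‑4‑[(tert‑butyldimethylsilyl)oxy]‑6‑[(2R)‑2‑{[(4R,5R)‑4,5‑dicyclohexyl‑1,3,2‑dioxaborolan‑2‑yl]oxy}pentadecyl]‑2‑methoxycyclohexa‑2,5‑dien‑1‑yl acetate | CCCCCCCCCCCCC[C@H](CC1=C[C@@H](O[Si](C)(C)C(C)(C)C)C=C(OC)[C@H]1OC(C)=O)OB1O[C@H](C2CCCCC2)[C@@H](C2CCCCC2)O1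
F6 | step 8 | (1Z,3E)‑2‑methoxy‑4‑[(triethylsilyl)oxy]buta‑1,3‑dien‑1‑yl acetate | CC(=O)O/C=C(OC)/C=C/O[Si](CC)(CC)CC
F7 | step 8 | rac‑(1S,4R,5S)‑2‑methoxy‑6‑methylidene‑5‑(4,4,5,5‑tetramethyl‑1,3,2‑dioxaborolan‑2‑yl)‑4‑[(triethylsilyl)oxy]cyclohex‑2‑en‑1‑yl acetate | C=C1[C@H](B2OC(C)(C)C(C)(C)O2)[C@@H](O[Si](CC)(CC)CC)C=C(OC)[C@H]1OC(C)=O
F8 | step 8 | (1S,4R)‑2‑methoxy‑6‑{(2R)‑2‑[(4,4,5,5‑tetramethyl‑1,3,2‑dioxaborolan‑2‑yl)oxy]pentadecyl}‑4‑[(triethylsilyl)oxy]cyclohexa‑2,5‑dien‑1‑yl acetate | CCCCCCCCCCCCC[C@H](CC1=C[C@@H](O[Si](CC)(CC)CC)C=C(OC)[C@H]1OC(C)=O)OB1OC(C)(C)C(C)(C)O1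
F9 | step 8 | (1S,4R)‑6‑[(2R)‑2‑hydroxypentadecyl]‑2‑methoxy‑4‑[(triethylsilyl)oxy]cyclohexa‑2,5‑dien‑1‑yl acetate | CCCCCCCCCCCCC[C@@H](O)CC1=C[C@@H](O[Si](CC)(CC)CC)C=C(OC)[C@H]1OC(C)=O
F10 | step 8 | (1S,4R)‑6‑[(2R)‑2‑(acetyloxy)pentadecyl]‑2‑methoxy‑4‑[(triethylsilyl)oxy]cyclohexa‑2,5‑dien‑1‑yl acetate | CCCCCCCCCCCCC[C@H](CC1=C[C@@H](O[Si](CC)(CC)CC)C=C(OC)[C@H]1OC(C)=O)OC(C)=O
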